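Assumption: the benzyl-protected building blocks 1 and 6 and (R)-epichlorohydrin 2 are bought. Chain positions are given in target numbering (C1 at the catechol ring, C3 the acetoxy carbon, C5 the free carbinol, C7 at the 4-hydroxyphenyl ring). The target is the anti (3R,5R) isomer.

## Retrosynthetic overview

1. Target 11 ⇐ tris-benzyl ether 10 by hydrogenolysis.
2. 10 ⇐ β-hydroxy ketone 8 by Evans–Tishchenko reduction with acetaldehyde, which puts the acetate on O3 and sets C5 anti to C3 in one step.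
3. 8 ⇐ epoxide 5 + thioester 7: the C4–C5 bond is made by a light-driven cobalt/nickel acylative epoxide opening (new).
4. 5 ⇐ benzyl chloride 1 + (R)-epichlorohydrin 2, which supplies C3; 7 ⇐ acid 6.
5. No ring is built: both benzene rings are bought, and the only ring formed is the oxirane of 5 (step 1), opened again in step 3.

## Route

Step 1
Reactants: 1 3,4-bis(benzyloxy)benzyl chloride (1.3 equiv); 2 (R)-epichlorohydrin (1.0 equiv)
Product: 5 (2R)-2-{2-[3,4-bis(benzyloxy)phenyl]ethyl}oxirane, via benzylic Grignard reagent 3 (not isolated), via chlorohydrin 4 (not isolated)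
Conditions: Mg, THF, 0 °C (slow addition of 1); then 2, CuI (10 mol%), THF, −40 → 0 °C; then NaOH (5 M aq), MeOH, rt
Reagents that add atoms: none
Why: CuI-catalysed SN2 opening of the epoxide at its unsubstituted carbon by the benzylic Grignard reagent, then Williamson ring closure of the chlorohydrin; the C–O bond at the stereocenter is never broken, so the (R) centre of 2 becomes the (R) centre of 5.

Step 2
Reactants: 6 3-[4-(benzyloxy)phenyl]propanoic acid
Product: 7 S-(pyridin-2-yl) 3-[4-(benzyloxy)phenyl]propanethioate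
Conditions: 2,2'-dipyridyl disulfide (1.2 equiv), PPh3 (1.2 equiv), CH2Cl2, rt
Reagents that add atoms: 2,2'-dipyridyl disulfide, c1ccc(nc1)SSc1ccccn1
Why: Mukaiyama redox condensation; the acyloxyphosphonium ion is captured by pyridine-2-thiolate to give the activated thioester.

Step 3
Reactants: 5 (2R)-2-{2-[3,4-bis(benzyloxy)phenyl]ethyl}oxirane (1.0 equiv); 7 S-(pyridin-2-yl) 3-[4-(benzyloxy)phenyl]propanethioate (1.5 equiv)
Product: 8 (5R)-7-[3,4-bis(benzyloxy)phenyl]-1-[4-(benzyloxy)phenyl]-5-hydroxyheptan-3-one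
Conditions: Co(TPP) (cobalt tetraphenylporphyrin, C44H28CoN4, 5 mol%), NiCl2(dme) (10 mol%), 4,4'-di-tert-butyl-2,2'-bipyridine (12 mol%), Zn dust (3 equiv), 2,4,6-collidinium chloride (2 equiv), degassed DMA, blue LEDs (450 nm), 25 °C
Reagents that add atoms: none
Why: Proposed new method: Zn reduces the achiral porphyrin to its monovalent cobalt anion, which opens 5 by SN2 at the terminal CH2 (collidinium as proton donor; any chlorohydrin formed converges on the same species) to a trivalent cobalt β-hydroxyalkyl complex whose Co–C bond is homolysed by blue light; the primary radical is captured by the divalent acyl nickel thiolate formed by oxidative addition of zerovalent nickel into the C(acyl)–S bond of 7, and reductive elimination from trivalent nickel forges C4–C5 while the untouched carbinol carbon keeps its (R) configuration; the closest known reaction types are the light-driven cobalamin/nickel linear-selective arylation of terminal epoxides with aryl halides and the nickel-catalysed reductive ketone synthesis from alkyl halides and 2-pyridyl thioesters, but this merger with an acyl electrophile and an achiral cobalt porphyrin to give a β-hydroxy ketone has not been shown.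

Step 4
Reactants: 8 (5R)-7-[3,4-bis(benzyloxy)phenyl]-1-[4-(benzyloxy)phenyl]-5-hydroxyheptan-3-one
Product: 10 (3R,5R)-1-[3,4-bis(benzyloxy)phenyl]-7-[4-(benzyloxy)phenyl]-5-hydroxyheptan-3-yl acetate, via acetaldehyde hemiacetal 9 (not isolated)
Conditions: MeCHO (8 equiv, freshly distilled), SmI2 (0.3 equiv), THF, −10 °C
Reagents that add atoms: acetaldehyde, CC=O
Why: Evans–Tishchenko reduction; the hemiacetal formed on the existing hydroxyl delivers its hydride intramolecularly to the ketone through a samarium-bridged chair, so the new carbinol (C5) is set anti to the bought centre (giving 5R) and the oxidised hemiacetal remains as the acetate on O3 only.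

Step 5
Reactants: 10 (3R,5R)-1-[3,4-bis(benzyloxy)phenyl]-7-[4-(benzyloxy)phenyl]-5-hydroxyheptan-3-yl acetate
Product: 11 (3R,5R)-1-(3,4-dihydroxyphenyl)-5-hydroxy-7-(4-hydroxyphenyl)heptan-3-yl acetate
Conditions: H2 (1 atm), Pd/C (10 wt% Pd), EtOAc, rt; filtration under Ar
Reagents that add atoms: none
Why: Hydrogenolysis of the three aryl benzyl ethers under neutral aprotic conditions, which leaves the secondary acetate in place (no base or alcohol solvent to trigger 1,3-acyl migration) and touches neither stereocenter.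

## Compound list

1 | 3,4-bis(benzyloxy)benzyl chloride [4-(chloromethyl)-1,2-bis(benzyloxy)benzene] | ClCc1ccc(OCc2ccccc2)c(OCc2ccccc2)c1 | starting material
2 | (R)-epichlorohydrin [(2R)-2-(chloromethyl)oxirane] | ClC[C@H]1CO1 | starting material
3 | [3,4-bis(benzyloxy)benzyl]magnesium chloride | Cl[Mg]Cc1ccc(OCc2ccccc2)c(OCc2ccccc2)c1 | intermediate (not isolated)
4 | (2R)-4-[3,4-bis(benzyloxy)phenyl]-1-chlorobutan-2-ol (present as its chloromagnesium alkoxide) | ClC[C@H](O)CCc1ccc(OCc2ccccc2)c(OCc2ccccc2)c1 | intermediate (not isolated)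
5 | (2R)-2-{2-[3,4-bis(benzyloxy)phenyl]ethyl}oxirane | C1[C@H](O1)CCc2ccc(OCc3ccccc3)c(OCc3ccccc3)c2 | intermediate
6 | 3-[4-(benzyloxy)phenyl]propanoic acid | OC(=O)CCc1ccc(OCc2ccccc2)cc1 | starting material
7 | S-(pyridin-2-yl) 3-[4-(benzyloxy)phenyl]propanethioate | O=C(CCc1ccc(OCc2ccccc2)cc1)Sc1ccccn1 | intermediate
8 | (5R)-7-[3,4-bis(benzyloxy)phenyl]-1-[4-(benzyloxy)phenyl]-5-hydroxyheptan-3-one | O=C(CCc1ccc(OCc2ccccc2)cc1)C[C@H](O)CCc1ccc(OCc2ccccc2)c(OCc2ccccc2)c1 | intermediate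
9 | (5R)-7-[3,4-bis(benzyloxy)phenyl]-1-[4-(benzyloxy)phenyl]-5-(1-hydroxyethoxy)heptan-3-one (samarium-bound hemiacetal, hemiacetal carbon undefined) | CC(O)O[C@H](CCc1ccc(OCc2ccccc2)c(OCc2ccccc2)c1)CC(=O)CCc1ccc(OCc2ccccc2)cc1 | intermediate (not isolated)
10 | (3R,5R)-1-[3,4-bis(benzyloxy)phenyl]-7-[4-(benzyloxy)phenyl]-5-hydroxyheptan-3-yl acetate | CC(=O)O[C@H](CCc1ccc(OCc2ccccc2)c(OCc2ccccc2)c1)C[C@H](O)CCc1ccc(OCc2ccccc2)cc1 | intermediate
11 | (3R,5R)-1-(3,4-dihydroxyphenyl)-5-hydroxy-7-(4-hydroxyphenyl)heptan-3-yl acetate | CC(=O)O[C@H](CCc1ccc(O)c(O)c1)C[C@H](O)CCc1ccc(O)cc1 | target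

## Step count and risks

Total steps: 5. Longest linear sequence: 4 (steps 1, 3, 4, 5); step 2 is a one-step side branch.

**Step 3 (the new acylative epoxide opening), highest risk.** The monovalent cobalt porphyrin may open the epoxide too slowly, the β-hydroxyalkyl radical may be lost to hydrogen abstraction (giving a methyl ketone or the reduced alcohol), or the carbinol may be O-acylated by 7. The fallback is the known dithiane acyl-anion route; it sets out from 5 and 7 and comes back at 8. Thioester 7 is reduced with i-Bu2AlH (CH2Cl2, −78 °C) to 3-[4-(benzyloxy)phenyl]propanal F1, which with propane-1,3-dithiol and BF3·OEt2 gives 2-{2-[4-(benzyloxy)phenyl]ethyl}-1,3-dithiane F2. Lithiation (t-BuLi, THF/HMPA, −78 °C) and addition of epoxide 5 opens the oxirane at its terminal carbon to (2R)-4-[3,4-bis(benzyloxy)phenyl]-1-(2-{2-[4-(benzyloxy)phenyl]ethyl}-1,3-dithian-2-yl)butan-2-ol F3. Dithiane removal with MeI and CaCO3 in aqueous MeCN returns β-hydroxy ketone 8 with the (R) carbinol intact.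

**Step 1 (benzylic Grignard opening).** The electron-rich benzylic Grignard reagent may undergo Wurtz homocoupling, and any direct displacement of chloride in 2 would erode the enantiomeric purity. The fallback avoids the organomagnesium altogether by an olefination route from the ascorbic-acid-derived chiral pool; it sets out from 1 and comes back at 5. Chloride 1 and PPh3 (toluene, reflux) give [3,4-bis(benzyloxy)benzyl]triphenylphosphonium chloride F4. Its ylide (NaN(SiMe3)2, THF, −78 °C) undergoes Wittig reaction with (S)-2,2-dimethyl-1,3-dioxolane-4-carbaldehyde (O=C[C@@H]1COC(C)(C)O1, bought) to give (4R)-4-{2-[3,4-bis(benzyloxy)phenyl]ethenyl}-2,2-dimethyl-1,3-dioxolane F5 as an E/Z mixture. Hydrogenation of the alkene only (H2, RhCl(PPh3)3, benzene/EtOH) gives (4R)-4-{2-[3,4-bis(benzyloxy)phenyl]ethyl}-2,2-dimethyl-1,3-dioxolane F6. Aqueous AcOH frees (2R)-4-[3,4-bis(benzyloxy)phenyl]butane-1,2-diol F7. Selective primary sulfonylation (TsCl, Bu2SnO 2 mol%, Et3N, CH2Cl2) gives (2R)-4-[3,4-bis(benzyloxy)phenyl]-2-hydroxybutyl 4-methylbenzenesulfonate F8, and K2CO3 in MeOH closes it to epoxide 5 with retention at the carbinol carbon.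

**Step 4 (Evans–Tishchenko with acetaldehyde).** Acetaldehyde is volatile and enolisable, so samarium-promoted self-condensation or incomplete hydride transfer may compete; retro-aldol cleavage of 8 is a lesser concern. The fallback replaces direct acetate transfer by a benzoate transfer and ester relay; it sets out from 8 and comes back at 10. Evans–Tishchenko reduction with non-enolisable PhCHO (SmI2 0.3 equiv, THF, −10 °C) gives (3R,5R)-1-[3,4-bis(benzyloxy)phenyl]-7-[4-(benzyloxy)phenyl]-5-hydroxyheptan-3-yl benzoate F9 with the same anti selectivity. Silylation (Et3SiCl, imidazole, DMF) gives (3R,5R)-1-[3,4-bis(benzyloxy)phenyl]-7-[4-(benzyloxy)phenyl]-5-[(triethylsilyl)oxy]heptan-3-yl benzoate F10. Reductive removal of the benzoate (i-Bu2AlH, CH2Cl2, −78 °C) gives (3R,5R)-1-[3,4-bis(benzyloxy)phenyl]-7-[4-(benzyloxy)phenyl]-5-[(triethylsilyl)oxy]heptan-3-ol F11. Acetylation (Ac2O, pyridine, DMAP) gives (3R,5R)-1-[3,4-bis(benzyloxy)phenyl]-7-[4-(benzyloxy)phenyl]-5-[(triethylsilyl)oxy]heptan-3-yl acetate F12, and buffered HF·pyridine (THF, 0 °C) removes the silyl group to give 10 without acyl migration.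

## Further compounds

F1 | step 3 | 3-[4-(benzyloxy)phenyl]propanal | O=CCCc1ccc(OCc2ccccc2)cc1
F2 | step 3 | 2-{2-[4-(benzyloxy)phenyl]ethyl}-1,3-dithiane | C1CSC(CCc2ccc(OCc3ccccc3)cc2)SC1
F3 | step 3 | (2R)-4-[3,4-bis(benzyloxy)phenyl]-1-(2-{2-[4-(benzyloxy)phenyl]ethyl}-1,3-dithian-2-yl)butan-2-ol | C1CSC(CCc2ccc(OCc3ccccc3)cc2)(C[C@H](O)CCc2ccc(OCc3ccccc3)c(OCc3ccccc3)c2)SC1
F4 | step 1 | [3,4-bis(benzyloxy)benzyl]triphenylphosphonium chloride | [Cl-].c1ccccc1[P+](c1ccccc1)(c1ccccc1)Cc1ccc(OCc2ccccc2)c(OCc2ccccc2)c1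
F5 | step 1 | (4R)-4-{2-[3,4-bis(benzyloxy)phenyl]ethenyl}-2,2-dimethyl-1,3-dioxolane (E/Z mixture) | C(=Cc1ccc(OCc2ccccc2)c(OCc2ccccc2)c1)[C@@H]3COC(C)(C)O3
F6 | step 1 | (4R)-4-{2-[3,4-bis(benzyloxy)phenyl]ethyl}-2,2-dimethyl-1,3-dioxolane | C(Cc1ccc(OCc2ccccc2)c(OCc2ccccc2)c1)[C@@H]3COC(C)(C)O3
F7 | step 1 | (2R)-4-[3,4-bis(benzyloxy)phenyl]butane-1,2-diol | OC[C@H](O)CCc1ccc(OCc2ccccc2)c(OCc2ccccc2)c1
F8 | step 1 | (2R)-4-[3,4-bis(benzyloxy)phenyl]-2-hydroxybutyl 4-methylbenzenesulfonate | Cc1ccc(cc1)S(=O)(=O)OC[C@H](O)CCc1ccc(OCc2ccccc2)c(OCc2ccccc2)c1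
F9 | step 4 | (3R,5R)-1-[3,4-bis(benzyloxy)phenyl]-7-[4-(benzyloxy)phenyl]-5-hydroxyheptan-3-yl benzoate | O=C(O[C@H](CCc1ccc(OCc2ccccc2)c(OCc2ccccc2)c1)C[C@H](O)CCc1ccc(OCc2ccccc2)cc1)c1ccccc1
F10 | step 4 | (3R,5R)-1-[3,4-bis(benzyloxy)phenyl]-7-[4-(benzyloxy)phenyl]-5-[(triethylsilyl)oxy]heptan-3-yl benzoate | O=C(O[C@H](CCc1ccc(OCc2ccccc2)c(OCc2ccccc2)c1)C[C@H](O[Si](CC)(CC)CC)CCc1ccc(OCc2ccccc2)cc1)c1ccccc1
F11 | step 4 | (3R,5R)-1-[3,4-bis(benzyloxy)phenyl]-7-[4-(benzyloxy)phenyl]-5-[(triethylsilyl)oxy]heptan-3-ol | O[C@H](CCc1ccc(OCc2ccccc2)c(OCc2ccccc2)c1)C[C@H](O[Si](CC)(CC)CC)CCc1ccc(OCc2ccccc2)cc1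
F12 | step 4 | (3R,5R)-1-[3,4-bis(benzyloxy)phenyl]-7-[4-(benzyloxy)phenyl]-5-[(triethylsilyl)oxy]heptan-3-yl acetate | CC(=O)O[C@H](CCc1ccc(OCc2ccccc2)c(OCc2ccccc2)c1)C[C@H](O[Si](CC)(CC)CC)CCc1ccc(OCc2ccccc2)cc1
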